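**Plan**

- Retrosynthetic cuts, in order: the C5–vinyl bond (Heck); O1–C2 of the dihydrobenzofuran (acid-triggered phenol closure); the C3–CH2OH bond together with the C2–O bond (Prins addition of two formaldehyde units to a C2=C3 stilbene); the stilbene C=C (Horner–Wadsworth–Emmons).
- Enabling feature: the CH2OH carbon on C3 and the ring oxygen on C2 are 1,3-related across C2–C3, and C2 is benzylic to the para-oxygenated 4-hydroxy-3,5-dimethoxyphenyl ring. This is the imprint of formaldehyde adding at C3 of an alkene whose C2 cation that ring stabilises.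
- Forward: a phosphonate from syringaldehyde and 5-bromo-2-hydroxy-3-methoxybenzaldehyde give the E-stilbene. After acylation of the phenol, the Prins step closes a 1,3-dioxane first, which is then switched to the 2,3-dihydrobenzofuran. The resorcinol styrene is joined last at C5 and all silyl groups are removed together.
- Stereochemistry: C3 (S) comes from enantioface selection by the chiral confined acid in the Prins step. C2 (R) is set afterwards as the trans partner of C3, under thermodynamic control, in the acid-mediated ring switch.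

Key step: step 7

Assumption: the sense of induction of the confined acid with a 1,2-diaryl alkene cannot be read from precedent. The catalyst antipode is the one that lets formaldehyde add to the Si face of the bromoaryl-bearing alkene carbon.

**Route**

Step 1
Reactants: 1 syringaldehyde (4-hydroxy-3,5-dimethoxybenzaldehyde)
Product: 2 3,5-dimethoxy-4-[(triisopropylsilyl)oxy]benzaldehyde
Conditions: iPr3SiCl (1.3 equiv), imidazole (2.5 equiv), DMF, rt
Reagents that add atoms: chlorotriisopropylsilane, CC(C)[Si](Cl)(C(C)C)C(C)C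
Why: Imidazole-promoted silylation masks the phenol as a base-tolerant, fluoride-labile aryl silyl ether that remains a para donor for the later benzylic cation, while the aldehyde is untouched.

Step 2
Reactants: 2 3,5-dimethoxy-4-[(triisopropylsilyl)oxy]benzaldehyde
Product: 3 {3,5-dimethoxy-4-[(triisopropylsilyl)oxy]phenyl}methanol
Conditions: NaBH4, MeOH–THF, 0 °C
Reagents that add atoms: none
Why: Borohydride reduction of the aryl aldehyde gives the benzylic alcohol, and the aryl silyl ether is inert to NaBH4 at 0 °C.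

Step 3
Reactants: 3 {3,5-dimethoxy-4-[(triisopropylsilyl)oxy]phenyl}methanol
Product: 4 [4-(bromomethyl)-2,6-dimethoxyphenoxy]triisopropylsilane
Conditions: CBr4, PPh3, CH2Cl2, 0 °C; used without storage
Reagents that add atoms: carbon tetrabromide, BrC(Br)(Br)Br
Why: The Appel reaction converts the electron-rich benzylic alcohol into the bromide under neutral conditions, so no acid is present that could ionise the product or touch the silyl ether.

Step 4
Reactants: 4 [4-(bromomethyl)-2,6-dimethoxyphenoxy]triisopropylsilane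
Product: 5 diethyl ({3,5-dimethoxy-4-[(triisopropylsilyl)oxy]phenyl}methyl)phosphonate
Conditions: P(OEt)3 (neat, excess), 120 °C
Reagents that add atoms: triethyl phosphite, CCOP(OCC)OCC
Why: In the Michaelis–Arbuzov reaction the phosphite displaces the reactive benzylic bromide and bromide dealkylates the phosphonium intermediate to the phosphonate.

Step 5
Reactants: 5 diethyl ({3,5-dimethoxy-4-[(triisopropylsilyl)oxy]phenyl}methyl)phosphonate; 6 5-bromo-2-hydroxy-3-methoxybenzaldehyde
Product: 7 4-bromo-2-[(E)-2-{3,5-dimethoxy-4-[(triisopropylsilyl)oxy]phenyl}ethenyl]-6-methoxyphenol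
Conditions: NaN(SiMe3)2 (2.2 equiv), THF, 0 °C to rt; aqueous NH4Cl
Reagents that add atoms: none
Why: In this Horner–Wadsworth–Emmons olefination one equivalent of the bulky amide base is spent on the phenol and the second forms the benzylic phosphonate anion, which adds to the aldehyde and eliminates phosphate to the E-stilbene expected for aryl aldehydes.

Step 6
Reactants: 7 4-bromo-2-[(E)-2-{3,5-dimethoxy-4-[(triisopropylsilyl)oxy]phenyl}ethenyl]-6-methoxyphenol
Product: 8 4-bromo-2-[(E)-2-{3,5-dimethoxy-4-[(triisopropylsilyl)oxy]phenyl}ethenyl]-6-methoxyphenyl pivalate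
Conditions: pivaloyl chloride, Et3N, DMAP (cat.), CH2Cl2, 0 °C to rt
Reagents that add atoms: pivaloyl chloride, CC(C)(C)C(=O)Cl
Why: DMAP-catalysed acylation turns the ortho phenol into a hindered, acid-stable, electron-poor ester, so that this ring cannot stabilise a cation on the alkene carbon next to it.

Step 7
Reactants: 8 4-bromo-2-[(E)-2-{3,5-dimethoxy-4-[(triisopropylsilyl)oxy]phenyl}ethenyl]-6-methoxyphenyl pivalate; 9 formaldehyde (charged as paraformaldehyde, two units taken up)
Product: 10 4-bromo-2-[(4S,5S)-4-{3,5-dimethoxy-4-[(triisopropylsilyl)oxy]phenyl}-1,3-dioxan-5-yl]-6-methoxyphenyl pivalate (trans)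
Conditions: confined imino-imidodiphosphate Brønsted acid (two 3,3'-diaryl-BINOL units, one P=N–SO2CF3 group; 5 mol%; enantiomer chosen for (4S,5S)-10), paraformaldehyde (5 equiv of CH2O), cyclohexane–CHCl3, rt
Reagents that add atoms: formaldehyde (as paraformaldehyde), C=O
Why: Proposed new method: the confined acid protonates a formaldehyde dimer, whose carbon is attacked by the alkene carbon next to the pivaloyloxy-bromoaryl ring (later C3) while positive charge builds on the carbon next to the silyloxy-dimethoxyphenyl ring (later C2), and the terminal oxygen of the C–CH2–O–CH2–O chain then bonds to that benzylic carbon. The closest known reaction type is the confined-Brønsted-acid-catalysed enantioselective Prins reaction of terminal styrenes with paraformaldehyde to 4-aryl-1,3-dioxanes, and what is new here is a 1,2-diaryl alkene as the olefin. The single new ring, the 1,3-dioxane, closes by O3–C4 bond formation, either as a 6-exo capture of the benzylic cation by the hemiformal oxygen or as the late bond of a concerted asynchronous [4+2]-type addition. C5 of the dioxane (C3 of the target) is set by the catalyst pocket, which must expose the Si face of the bromoaryl-bearing alkene carbon, whereas C4 follows from suprafacial delivery to the E-alkene (trans, 4S) and is replaced later, so only C5 has to be right. The step needs regioselectivity, which the para-silyloxy donor on one ring against the acyloxy, bromo and meta-methoxy groups on the other should secure, and it needs the alkene to outrun Friedel–Crafts hydroxymethylation of the trioxygenated ring, which the pocket and the higher nucleophilicity of the donor-conjugated stilbene should favour.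

Step 8
Reactants: 10 4-bromo-2-[(4S,5S)-4-{3,5-dimethoxy-4-[(triisopropylsilyl)oxy]phenyl}-1,3-dioxan-5-yl]-6-methoxyphenyl pivalate
Product: 11 4-bromo-2-[(4S,5S)-4-{3,5-dimethoxy-4-[(triisopropylsilyl)oxy]phenyl}-1,3-dioxan-5-yl]-6-methoxyphenol
Conditions: iBu2AlH (3 equiv), CH2Cl2, −78 °C; aqueous sodium potassium tartrate
Reagents that add atoms: none
Why: Hydride reduction of the aryl ester at −78 °C frees the phenol (the acyl group leaves as neopentyl alcohol) without touching the aryl silyl ether, the aryl bromide or the formal acetal, and both stereocentres are spectators.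

Step 9
Reactants: 11 4-bromo-2-[(4S,5S)-4-{3,5-dimethoxy-4-[(triisopropylsilyl)oxy]phenyl}-1,3-dioxan-5-yl]-6-methoxyphenol
Product: 13 [(2R,3S)-5-bromo-2-{3,5-dimethoxy-4-[(triisopropylsilyl)oxy]phenyl}-7-methoxy-2,3-dihydro-1-benzofuran-3-yl]methanol, via hemiformal 12 (not isolated)
Conditions: TsOH·H2O (0.2 equiv), CH2Cl2–MeOH (9:1), rt to 40 °C
Reagents that add atoms: none
Why: In this acid-catalysed SN1 cycloetherification the benzylic C–O bond of the acetal ionises to a para-silyloxy-stabilised quinone-methide-type cation, the ortho phenol closes the five-membered ring (5-exo), the hemiformal arm gives up its CH2 to methanol, and because the closure is reversible under the acid the aryl group at C2 should settle trans to the fixed C3 centre (2R).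

Step 10
Reactants: 14 3,5-dihydroxybenzaldehyde
Product: 15 3,5-bis[(triisopropylsilyl)oxy]benzaldehyde
Conditions: iPr3SiCl (2.5 equiv), imidazole (5 equiv), DMF, rt
Reagents that add atoms: chlorotriisopropylsilane, CC(C)[Si](Cl)(C(C)C)C(C)C
Why: Imidazole-promoted silylation of both phenols gives a resorcinol unit that tolerates ylide and amine bases and is unmasked in the same final fluoride step as the third silyl ether.

Step 11
Reactants: 15 3,5-bis[(triisopropylsilyl)oxy]benzaldehyde
Product: 16 1-ethenyl-3,5-bis[(triisopropylsilyl)oxy]benzene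
Conditions: Ph3PCH3Br, KOtBu, THF, 0 °C; then the aldehyde, 0 °C to rt
Reagents that add atoms: methyltriphenylphosphonium bromide, C[P+](c1ccccc1)(c1ccccc1)c1ccccc1.[Br-]
Why: Wittig methylenation of the aryl aldehyde with the preformed non-stabilised ylide gives the terminal styrene, the butoxide being consumed before the silyl ethers are exposed to it.

Step 12
Reactants: 13 [(2R,3S)-5-bromo-2-{3,5-dimethoxy-4-[(triisopropylsilyl)oxy]phenyl}-7-methoxy-2,3-dihydro-1-benzofuran-3-yl]methanol; 16 1-ethenyl-3,5-bis[(triisopropylsilyl)oxy]benzene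
Product: 17 [(2R,3S)-5-[(E)-2-{3,5-bis[(triisopropylsilyl)oxy]phenyl}ethenyl]-2-{3,5-dimethoxy-4-[(triisopropylsilyl)oxy]phenyl}-7-methoxy-2,3-dihydro-1-benzofuran-3-yl]methanol
Conditions: Pd(OAc)2 (5 mol%), tBu3P·HBF4 (10 mol%), Cy2NMe (1.5 equiv), 1,4-dioxane, 80 °C
Reagents that add atoms: none
Why: In this Mizoroki–Heck reaction zerovalent palladium carrying the bulky electron-rich phosphine inserts into the electron-rich C5–Br bond, and syn carbopalladation at the terminal styrene carbon followed by syn β-hydride elimination gives the E-stilbene, with the free alcohol, the silyl ethers and both stereocentres not involved.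

Step 13
Reactants: 17 [(2R,3S)-5-[(E)-2-{3,5-bis[(triisopropylsilyl)oxy]phenyl}ethenyl]-2-{3,5-dimethoxy-4-[(triisopropylsilyl)oxy]phenyl}-7-methoxy-2,3-dihydro-1-benzofuran-3-yl]methanol
Product: 18 Gnetucleistol F, 5-[(E)-2-[(2R,3S)-2-(4-hydroxy-3,5-dimethoxyphenyl)-3-(hydroxymethyl)-7-methoxy-2,3-dihydro-1-benzofuran-5-yl]ethenyl]benzene-1,3-diol
Conditions: Bu4NF (3.3 equiv), AcOH (3.3 equiv), THF, 0 °C to rt
Reagents that add atoms: none
Why: Fluoride cleaves all three aryl Si–O bonds (driven by Si–F bond formation), while the acetic acid buffer keeps the phenols protonated so that the stilbene, the resorcinol and the para-hydroxybenzylic O1–C2 bond are not exposed to phenoxide-driven oxidation or quinone-methide ring opening.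

**Compound list**

1 | syringaldehyde (4-hydroxy-3,5-dimethoxybenzaldehyde) | COc1cc(C=O)cc(OC)c1O | starting material
2 | 3,5-dimethoxy-4-[(triisopropylsilyl)oxy]benzaldehyde | COc1cc(C=O)cc(OC)c1O[Si](C(C)C)(C(C)C)C(C)C | intermediate
3 | {3,5-dimethoxy-4-[(triisopropylsilyl)oxy]phenyl}methanol | COc1cc(CO)cc(OC)c1O[Si](C(C)C)(C(C)C)C(C)C | intermediate
4 | [4-(bromomethyl)-2,6-dimethoxyphenoxy]triisopropylsilane | COc1cc(CBr)cc(OC)c1O[Si](C(C)C)(C(C)C)C(C)C | intermediate
5 | diethyl ({3,5-dimethoxy-4-[(triisopropylsilyl)oxy]phenyl}methyl)phosphonate | CCOP(=O)(Cc1cc(OC)c(O[Si](C(C)C)(C(C)C)C(C)C)c(OC)c1)OCC | intermediate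
6 | 5-bromo-2-hydroxy-3-methoxybenzaldehyde | COc1cc(Br)cc(C=O)c1O | starting material
7 | 4-bromo-2-[(E)-2-{3,5-dimethoxy-4-[(triisopropylsilyl)oxy]phenyl}ethenyl]-6-methoxyphenol | COc1cc(/C=C/c2cc(Br)cc(OC)c2O)cc(OC)c1O[Si](C(C)C)(C(C)C)C(C)C | intermediate
8 | 4-bromo-2-[(E)-2-{3,5-dimethoxy-4-[(triisopropylsilyl)oxy]phenyl}ethenyl]-6-methoxyphenyl pivalate | COc1cc(/C=C/c2cc(Br)cc(OC)c2OC(=O)C(C)(C)C)cc(OC)c1O[Si](C(C)C)(C(C)C)C(C)C | intermediate
9 | formaldehyde (charged as paraformaldehyde) | C=O | starting material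
10 | 4-bromo-2-[(4S,5S)-4-{3,5-dimethoxy-4-[(triisopropylsilyl)oxy]phenyl}-1,3-dioxan-5-yl]-6-methoxyphenyl pivalate (trans) | COc1cc([C@H]2OCOC[C@@H]2c2cc(Br)cc(OC)c2OC(=O)C(C)(C)C)cc(OC)c1O[Si](C(C)C)(C(C)C)C(C)C | intermediate
11 | 4-bromo-2-[(4S,5S)-4-{3,5-dimethoxy-4-[(triisopropylsilyl)oxy]phenyl}-1,3-dioxan-5-yl]-6-methoxyphenol | COc1cc([C@H]2OCOC[C@@H]2c2cc(Br)cc(OC)c2O)cc(OC)c1O[Si](C(C)C)(C(C)C)C(C)C | intermediate
12 | {[(2R,3S)-5-bromo-2-{3,5-dimethoxy-4-[(triisopropylsilyl)oxy]phenyl}-7-methoxy-2,3-dihydro-1-benzofuran-3-yl]methoxy}methanol (hemiformal) | COc1cc([C@@H]2Oc3c(OC)cc(Br)cc3[C@H]2COCO)cc(OC)c1O[Si](C(C)C)(C(C)C)C(C)C | intermediate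
13 | [(2R,3S)-5-bromo-2-{3,5-dimethoxy-4-[(triisopropylsilyl)oxy]phenyl}-7-methoxy-2,3-dihydro-1-benzofuran-3-yl]methanol | COc1cc([C@@H]2Oc3c(OC)cc(Br)cc3[C@H]2CO)cc(OC)c1O[Si](C(C)C)(C(C)C)C(C)C | intermediate
14 | 3,5-dihydroxybenzaldehyde | O=Cc1cc(O)cc(O)c1 | starting material
15 | 3,5-bis[(triisopropylsilyl)oxy]benzaldehyde | O=Cc1cc(O[Si](C(C)C)(C(C)C)C(C)C)cc(O[Si](C(C)C)(C(C)C)C(C)C)c1 | intermediate
16 | 1-ethenyl-3,5-bis[(triisopropylsilyl)oxy]benzene | C=Cc1cc(O[Si](C(C)C)(C(C)C)C(C)C)cc(O[Si](C(C)C)(C(C)C)C(C)C)c1 | intermediate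
17 | [(2R,3S)-5-[(E)-2-{3,5-bis[(triisopropylsilyl)oxy]phenyl}ethenyl]-2-{3,5-dimethoxy-4-[(triisopropylsilyl)oxy]phenyl}-7-methoxy-2,3-dihydro-1-benzofuran-3-yl]methanol | COc1cc([C@@H]2Oc3c(OC)cc(/C=C/c4cc(O[Si](C(C)C)(C(C)C)C(C)C)cc(O[Si](C(C)C)(C(C)C)C(C)C)c4)cc3[C@H]2CO)cc(OC)c1O[Si](C(C)C)(C(C)C)C(C)C | intermediate
18 | Gnetucleistol F | COc1cc([C@@H]2Oc3c(OC)cc(/C=C/c4cc(O)cc(O)c4)cc3[C@H]2CO)cc(OC)c1O | target

**Step count and risks**

Total step count: 13. Longest linear sequence: 11 steps (steps 1–9, 12 and 13, from syringaldehyde).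

Steps most likely to fail:

1. Step 7 (Prins). The 1,2-diaryl alkene may turn over slowly inside the confined pocket, the enantioface discrimination at the bromoaryl-bearing carbon may be weak, or Friedel–Crafts hydroxymethylation of the trioxygenated ring may compete. The fallback uses known chemistry and replaces catalyst control by diastereomer separation. It sets out from 7, whose phenol is acylated with (S)-α-methoxy-α-(trifluoromethyl)phenylacetyl chloride (Et3N, DMAP, CH2Cl2) to the equally electron-poor chiral ester 4-bromo-2-[(E)-2-{3,5-dimethoxy-4-[(triisopropylsilyl)oxy]phenyl}ethenyl]-6-methoxyphenyl (2R)-3,3,3-trifluoro-2-methoxy-2-phenylpropanoate F1. A classical Prins reaction with paraformaldehyde and an achiral strong acid (Tf2NH, CH2Cl2, 0 °C) should then give the two trans-dioxanes as diastereomers: the (4S,5S)-dioxane (2R)-3,3,3-trifluoro-2-methoxy-2-phenylpropanoate F2 and the (4R,5R)-dioxane (2R)-3,3,3-trifluoro-2-methoxy-2-phenylpropanoate F3. These are to be separated by chromatography or crystallisation and assigned by X-ray diffraction using the bromine atom. Treating F2 with iBu2AlH (CH2Cl2, −78 °C) cleaves the aryl ester and comes back to the route at 11.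

2. Step 9 (ring switch). The formal may resist benzylic ionisation at acidities that the C3 arm tolerates, and forcing the acid may bring proton loss from C3 of the cation (stilbene formation, erosion of the C3 configuration) or loss of the C3 arm as formaldehyde. The fallback separates acetal removal from ring closure. It sets out from 11: Me2BBr (CH2Cl2, −78 °C, then aqueous NaHCO3) attacks the formal at its methylene carbon and should release (1S,2S)-2-(5-bromo-2-hydroxy-3-methoxyphenyl)-1-{3,5-dimethoxy-4-[(triisopropylsilyl)oxy]phenyl}propane-1,3-diol F4. Its free benzylic alcohol ionises under far weaker acid (pyridinium p-toluenesulfonate, CH2Cl2, rt) and closes by cyclodehydration to the trans-dihydrobenzofuran, coming back at 13.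

3. Step 12 (Heck). Oxidative addition into the electron-rich aryl bromide may be slow, and prolonged heating may lead to silyl loss or to insertion with the wrong regiochemistry (1,1-diaryl ethene). The fallback changes the coupling mode. It sets out from 15: the boron variant of the Takai olefination (2-(dichloromethyl)-4,4,5,5-tetramethyl-1,3,2-dioxaborolane, CrCl2, LiI, THF, rt) should give 2-[(E)-2-{3,5-bis[(triisopropylsilyl)oxy]phenyl}ethenyl]-4,4,5,5-tetramethyl-1,3,2-dioxaborolane F5. This is joined to bromide 13 by Suzuki–Miyaura coupling (PdCl2(dppf), K3PO4, 1,4-dioxane–H2O, 70 °C) and comes back at 17.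

Further compounds
F1 | step 7 | 4-bromo-2-[(E)-2-{3,5-dimethoxy-4-[(triisopropylsilyl)oxy]phenyl}ethenyl]-6-methoxyphenyl (2R)-3,3,3-trifluoro-2-methoxy-2-phenylpropanoate | COc1cc(/C=C/c2cc(Br)cc(OC)c2OC(=O)[C@](OC)(c3ccccc3)C(F)(F)F)cc(OC)c1O[Si](C(C)C)(C(C)C)C(C)C
F2 | step 7 | 4-bromo-2-[(4S,5S)-4-{3,5-dimethoxy-4-[(triisopropylsilyl)oxy]phenyl}-1,3-dioxan-5-yl]-6-methoxyphenyl (2R)-3,3,3-trifluoro-2-methoxy-2-phenylpropanoate | COc1cc([C@H]2OCOC[C@@H]2c2cc(Br)cc(OC)c2OC(=O)[C@](OC)(c3ccccc3)C(F)(F)F)cc(OC)c1O[Si](C(C)C)(C(C)C)C(C)C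
F3 | step 7 | 4-bromo-2-[(4R,5R)-4-{3,5-dimethoxy-4-[(triisopropylsilyl)oxy]phenyl}-1,3-dioxan-5-yl]-6-methoxyphenyl (2R)-3,3,3-trifluoro-2-methoxy-2-phenylpropanoate | COc1cc([C@@H]2OCOC[C@H]2c2cc(Br)cc(OC)c2OC(=O)[C@](OC)(c3ccccc3)C(F)(F)F)cc(OC)c1O[Si](C(C)C)(C(C)C)C(C)C
F4 | step 9 | (1S,2S)-2-(5-bromo-2-hydroxy-3-methoxyphenyl)-1-{3,5-dimethoxy-4-[(triisopropylsilyl)oxy]phenyl}propane-1,3-diol | COc1cc([C@@H](O)[C@H](CO)c2cc(Br)cc(OC)c2O)cc(OC)c1O[Si](C(C)C)(C(C)C)C(C)C
F5 | step 12 | 2-[(E)-2-{3,5-bis[(triisopropylsilyl)oxy]phenyl}ethenyl]-4,4,5,5-tetramethyl-1,3,2-dioxaborolane | CC(C)[Si](Oc1cc(/C=C/B2OC(C)(C)C(C)(C)O2)cc(O[Si](C(C)C)(C(C)C)C(C)C)c1)(C(C)C)C(C)C
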